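Everything rests on cutting the sp3–sp2 bond between the α-carbon (C2) of the (Z)-5-(furan-3-yl)pent-2-enoic acid unit and the CH2 that leads back to the stereocentre. A palladium-catalysed Negishi coupling forms this bond in one operation: a C21 primary alkylzinc iodide, built from (R)-carvone and already carrying the isopropenyl stereocentre, the E-trisubstituted alkene and the first Z-enoate, meets a C9 methyl (E)-2-bromo-5-(furan-3-yl)pent-2-enoate. The step exploits the acid α-carbon, normally an enolate nucleophile, as a vinyl electrophile whose bromine sits cis to the vinylic hydrogen, so that retention delivers the Z-enoate with the furan ring intact.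

Key step: step 15

Step 1
Reactants: 1 (R)-(−)-carvone
Product: 2 (1R,4R,6R)-1-methyl-4-(prop-1-en-2-yl)-7-oxabicyclo[4.1.0]heptan-2-one (trans-carvone epoxide)
Conditions: 30% aq. H2O2, NaOH (cat.), MeOH, 0 °C
Reagents that add atoms: hydrogen peroxide, OO
Why: Weitz–Scheffer nucleophilic epoxidation attacks only the electron-poor enone C=C bond, anti to the isopropenyl-bearing carbon, and leaves the isopropenyl group alone; both new stereocentres are erased in step 2.

Step 2
Reactants: 2 trans-carvone epoxide
Product: 4 (3S)-3-(prop-1-en-2-yl)hept-5-ynal, via epoxy ketone tosylhydrazone 3 (not isolated)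
Conditions: TsNHNH2, AcOH/CH2Cl2, −20 °C to rt
Reagents that add atoms: none
Why: Eschenmoser–Tanabe fragmentation, in which the tosylhydrazone opens the epoxide and the resulting alkoxide cleaves the former C2–C3 ring bond with loss of N2 and sulfinate, should give the methyl alkyne and the aldehyde without touching the stereocentre.

Step 3
Reactants: 4 (3S)-3-(prop-1-en-2-yl)hept-5-ynal
Product: 5 (3S)-3-(prop-1-en-2-yl)hept-5-yn-1-ol
Conditions: NaBH4, MeOH, 0 °C
Reagents that add atoms: none
Why: Chemoselective borohydride reduction of the aldehyde, which leaves the alkyne and the isopropenyl group unchanged.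

Step 4
Reactants: 5 (3S)-3-(prop-1-en-2-yl)hept-5-yn-1-ol
Product: 7 (3S,5E)-6-iodo-3-(prop-1-en-2-yl)hept-5-en-1-ol, via alkenylzirconocene chloride 6 (not isolated)
Conditions: Cp2Zr(H)Cl (2.3 equiv), THF, rt to 45 °C; then I2, 0 °C
Reagents that add atoms: iodine, II
Why: Hydrozirconation–iodinolysis, in which one equivalent of hydride is consumed by the hydroxyl group, syn addition of Zr–H and equilibration by the excess hydride should place zirconium on the less hindered methyl-bearing alkyne carbon, and iodinolysis with retention gives the (E)-iodide while the hindered isopropenyl group reacts far more slowly.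

Step 5
Reactants: 7 (3S,5E)-6-iodo-3-(prop-1-en-2-yl)hept-5-en-1-ol; 8 acrolein diethyl acetal (3,3-diethoxyprop-1-ene)
Product: 10 (3S,5E)-9,9-diethoxy-6-methyl-3-(prop-1-en-2-yl)non-5-en-1-ol, via B-alkyl-9-BBN borane 9 (not isolated)
Conditions: 8, 9-BBN, THF, 0 °C to rt; then 7, PdCl2(dppf) (5 mol %), AsPh3, Cs2CO3, DMF/H2O, rt
Reagents that add atoms: none
Why: B-alkyl Suzuki–Miyaura coupling, in which anti-Markovnikov hydroboration of the vinyl group of 8 is followed by stereoretentive coupling with the vinyl iodide under aqueous base that tolerates the free hydroxyl group.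

Step 6
Reactants: 10 (3S,5E)-9,9-diethoxy-6-methyl-3-(prop-1-en-2-yl)non-5-en-1-ol
Product: 11 (4E,7S)-9-hydroxy-4-methyl-7-(prop-1-en-2-yl)non-4-enal
Conditions: 1 M HCl (cat.), THF/H2O, rt
Reagents that add atoms: water, O
Why: Acid-catalysed hydrolysis of the acyclic diethyl acetal is fast under dilute acid at room temperature, conditions under which the two alkenes should survive.

Step 7
Reactants: 12 methyl 2-[bis(2,2,2-trifluoroethoxy)phosphoryl]acetate; 13 5-bromo-2-methylpent-2-ene
Product: 15 methyl 2-[bis(2,2,2-trifluoroethoxy)phosphoryl]-6-methylhept-5-enoate (racemic), via sodium phosphonate anion 14 (not isolated)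
Conditions: NaH, DMF, 0 °C; then 13, NaI (cat.), 50 °C
Reagents that add atoms: none
Why: SN2 C-alkylation of the stabilised phosphonoacetate anion by the primary bromide, assisted by in situ Finkelstein exchange to the iodide.

Step 8
Reactants: 11 (4E,7S)-9-hydroxy-4-methyl-7-(prop-1-en-2-yl)non-4-enal; 15 methyl 2-[bis(2,2,2-trifluoroethoxy)phosphoryl]-6-methylhept-5-enoate
Product: 17 methyl (2Z,6E,9S)-11-hydroxy-6-methyl-2-(4-methylpent-3-en-1-yl)-9-(prop-1-en-2-yl)undeca-2,6-dienoate, via potassium phosphonate anion 16 (not isolated)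
Conditions: 15, KN(SiMe3)2, 18-crown-6, THF, −78 °C; then 11
Reagents that add atoms: none
Why: Still–Gennari variant of the Horner–Wadsworth–Emmons olefination, in which the electron-poor bis(trifluoroethyl) phosphonate and the crown-complexed potassium ion make the addition irreversible so that the ester should end up cis to the aldehyde-derived chain (Z), while the stabilised anion does not deprotonate the free alcohol.

Step 9
Reactants: 17 methyl (2Z,6E,9S)-11-hydroxy-6-methyl-2-(4-methylpent-3-en-1-yl)-9-(prop-1-en-2-yl)undeca-2,6-dienoate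
Product: 18 methyl (2Z,6E,9S)-11-iodo-6-methyl-2-(4-methylpent-3-en-1-yl)-9-(prop-1-en-2-yl)undeca-2,6-dienoate
Conditions: I2, PPh3, imidazole, CH2Cl2, 0 °C
Reagents that add atoms: iodine, II
Why: Appel-type iodination, an SN2 displacement of the activated primary oxyphosphonium by iodide that does not affect the alkenes or the ester.

Step 10
Reactants: 19 3-bromofuran; 20 oxetane
Product: 22 3-(furan-3-yl)propan-1-ol, via 3-furyllithium 21 (not isolated)
Conditions: 19, n-BuLi, THF, −78 °C; then 20, BF3·OEt2, −78 °C
Reagents that add atoms: none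
Why: Bromine–lithium exchange gives 3-furyllithium, kept at −78 °C to prevent isomerisation to the 2-lithio species, and BF3-activated SN2 ring opening of oxetane installs the three-carbon alcohol chain.

Step 11
Reactants: 22 3-(furan-3-yl)propan-1-ol
Product: 23 3-(furan-3-yl)propanal
Conditions: Dess–Martin periodinane, NaHCO3, CH2Cl2, 0 °C to rt
Reagents that add atoms: none
Why: Dess–Martin oxidation converts the primary alcohol to the aldehyde under buffered, non-acidic conditions that the furan ring tolerates.

Step 12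
Reactants: 12 methyl 2-[bis(2,2,2-trifluoroethoxy)phosphoryl]acetate
Product: 24 methyl 2-[bis(2,2,2-trifluoroethoxy)phosphoryl]-2,2-dibromoacetate
Conditions: Br2, aq. NaOH (NaOBr), 0 °C, short contact
Reagents that add atoms: bromine, BrBr
Why: Electrophilic α-bromination of the active methylene by hypobromite runs through to the dibromide because the monobromide is the stronger acid.

Step 13
Reactants: 24 methyl 2-[bis(2,2,2-trifluoroethoxy)phosphoryl]-2,2-dibromoacetate
Product: 25 methyl 2-[bis(2,2,2-trifluoroethoxy)phosphoryl]-2-bromoacetate (racemic)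
Conditions: SnCl2·2H2O, EtOH/H2O, 0 °C
Reagents that add atoms: none
Why: Halophilic reduction by divalent tin removes one bromine from the gem-dibromide and should stop at the less electrophilic monobromide.

Step 14
Reactants: 23 3-(furan-3-yl)propanal; 25 methyl 2-[bis(2,2,2-trifluoroethoxy)phosphoryl]-2-bromoacetate
Product: 27 methyl (2E)-2-bromo-5-(furan-3-yl)pent-2-enoate, via potassium bromophosphonate anion 26 (not isolated)
Conditions: 25, KOt-Bu, 18-crown-6, THF, −78 °C; then 23
Reagents that add atoms: none
Why: Horner–Wadsworth–Emmons olefination with the bromo analogue of the Still–Gennari reagent, under the same kinetic control, should place the ester cis to the alkyl chain and the bromine cis to the vinylic hydrogen, which is the (E)-α-bromo enoate.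

Step 15
Reactants: 18 methyl (2Z,6E,9S)-11-iodo-6-methyl-2-(4-methylpent-3-en-1-yl)-9-(prop-1-en-2-yl)undeca-2,6-dienoate; 27 methyl (2E)-2-bromo-5-(furan-3-yl)pent-2-enoate
Product: 29 dimethyl (2Z,6E,9R,12Z)-12-[3-(furan-3-yl)propylidene]-6-methyl-2-(4-methylpent-3-en-1-yl)-9-(prop-1-en-2-yl)tridec-2,6-dienedioate, via alkylzinc iodide 28 (not isolated)
Conditions: 18, Zn dust (activated with BrCH2CH2Br, Me3SiCl), LiCl, THF, 40 °C; then 27, PdCl2(dppf) (5 mol %), THF/NMP, 25 to 45 °C
Reagents that add atoms: none
Why: Zinc inserts into the primary C–I bond of 18 to give the ester-tolerant alkylzinc iodide 28, zerovalent palladium adds oxidatively to the C(sp2)–Br bond of 27 with retention, transmetalation delivers the alkyl group and reductive elimination forms the CH2–C(α) bond. The closest known reaction type is the Negishi alkyl–alkenyl coupling of α-halo enoates and α-iodo enones with primary alkylzinc halides, which proceeds with retention of alkene geometry. No ring is closed and no stereocentre is formed, and the existing centre lies three bonds from the reacting carbon and is not touched. The step needs geometric fidelity at the α-palladated enoate, which fast transmetalation by the organozinc should secure, so that the chain replaces the bromine cis to the vinylic hydrogen and the ester stays cis to the furylethyl group (Z). It needs reductive elimination to outrun β-hydride elimination of the primary alkyl group, for which the wide-bite-angle dppf ligand is chosen. It needs the alkyl carbon to react as a two-electron nucleophile, because a free radical there would cyclise 5-exo onto the C6=C7 alkene, whereas the organozinc is inert towards both enoates, the isopropenyl group and the furan ring.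

Step 16
Reactants: 29 dimethyl (2Z,6E,9R,12Z)-12-[3-(furan-3-yl)propylidene]-6-methyl-2-(4-methylpent-3-en-1-yl)-9-(prop-1-en-2-yl)tridec-2,6-dienedioate
Product: 30 (2Z,6E,9R,12Z)-12-[3-(furan-3-yl)propylidene]-6-methyl-2-(4-methylpent-3-en-1-yl)-9-(prop-1-en-2-yl)tridec-2,6-dienedioic acid (CNP0235727.1)
Conditions: LiOH·H2O, THF/MeOH/H2O, 40 °C; then 1 M HCl to pH 3, 0 °C
Reagents that add atoms: lithium hydroxide, [Li+].[OH-]
Why: Saponification of both methyl esters by acyl–oxygen cleavage under mild base should not isomerise the Z-enoates, and brief cold acidification spares the furan ring and the alkenes.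

Compound list
1 | (R)-(−)-carvone | CC1=CC[C@H](CC1=O)C(C)=C | starting material
2 | (1R,4R,6R)-1-methyl-4-(prop-1-en-2-yl)-7-oxabicyclo[4.1.0]heptan-2-one | C[C@@]12O[C@@H]1C[C@H](CC2=O)C(C)=C | intermediate
3 | p-toluenesulfonylhydrazone of 2 | C[C@@]12O[C@@H]1C[C@H](CC2=NNS(=O)(=O)c1ccc(C)cc1)C(C)=C | intermediate
4 | (3S)-3-(prop-1-en-2-yl)hept-5-ynal | C=C(C)[C@@H](CC#CC)CC=O | intermediate
5 | (3S)-3-(prop-1-en-2-yl)hept-5-yn-1-ol | C=C(C)[C@@H](CC#CC)CCO | intermediate
6 | alkenylzirconocene chloride of 5 (Zr on the methyl-bearing alkene carbon, cis to the vinylic H; hydroxyl as zirconium alkoxide) | C=C(C)[C@@H](C/C=C(\C)[Zr](Cl)(C1C=CC=C1)C1C=CC=C1)CCO[Zr](Cl)(C1C=CC=C1)C1C=CC=C1 | intermediate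
7 | (3S,5E)-6-iodo-3-(prop-1-en-2-yl)hept-5-en-1-ol | C=C(C)[C@@H](C/C=C(\C)I)CCO | intermediate
8 | acrolein diethyl acetal (3,3-diethoxyprop-1-ene) | C=CC(OCC)OCC | starting material
9 | 9-(3,3-diethoxypropyl)-9-borabicyclo[3.3.1]nonane | CCOC(CCB1C2CCCC1CCC2)OCC | intermediate
10 | (3S,5E)-9,9-diethoxy-6-methyl-3-(prop-1-en-2-yl)non-5-en-1-ol | C=C(C)[C@@H](C/C=C(\C)CCC(OCC)OCC)CCO | intermediate
11 | (4E,7S)-9-hydroxy-4-methyl-7-(prop-1-en-2-yl)non-4-enal | C=C(C)[C@@H](C/C=C(\C)CCC=O)CCO | intermediate
12 | methyl 2-[bis(2,2,2-trifluoroethoxy)phosphoryl]acetate | COC(=O)CP(=O)(OCC(F)(F)F)OCC(F)(F)F | starting material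
13 | 5-bromo-2-methylpent-2-ene | CC(C)=CCCBr | starting material
14 | sodium salt of 12 (phosphonate carbanion) | [Na+].COC(=O)[CH-]P(=O)(OCC(F)(F)F)OCC(F)(F)F | intermediate
15 | methyl 2-[bis(2,2,2-trifluoroethoxy)phosphoryl]-6-methylhept-5-enoate (racemic) | COC(=O)C(CCC=C(C)C)P(=O)(OCC(F)(F)F)OCC(F)(F)F | intermediate
16 | potassium salt of 15 (phosphonate carbanion) | [K+].COC(=O)[C-](CCC=C(C)C)P(=O)(OCC(F)(F)F)OCC(F)(F)F | intermediate
17 | methyl (2Z,6E,9S)-11-hydroxy-6-methyl-2-(4-methylpent-3-en-1-yl)-9-(prop-1-en-2-yl)undeca-2,6-dienoate | C=C(C)[C@@H](C/C=C(\C)CC/C=C(/CCC=C(C)C)C(=O)OC)CCO | intermediate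
18 | methyl (2Z,6E,9S)-11-iodo-6-methyl-2-(4-methylpent-3-en-1-yl)-9-(prop-1-en-2-yl)undeca-2,6-dienoate | C=C(C)[C@@H](C/C=C(\C)CC/C=C(/CCC=C(C)C)C(=O)OC)CCI | intermediate
19 | 3-bromofuran | Brc1ccoc1 | starting material
20 | oxetane | C1COC1 | starting material
21 | 3-furyllithium | [Li]c1ccoc1 | intermediate
22 | 3-(furan-3-yl)propan-1-ol | OCCCc1ccoc1 | intermediate
23 | 3-(furan-3-yl)propanal | O=CCCc1ccoc1 | intermediate
24 | methyl 2-[bis(2,2,2-trifluoroethoxy)phosphoryl]-2,2-dibromoacetate | COC(=O)C(Br)(Br)P(=O)(OCC(F)(F)F)OCC(F)(F)F | intermediate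
25 | methyl 2-[bis(2,2,2-trifluoroethoxy)phosphoryl]-2-bromoacetate (racemic) | COC(=O)C(Br)P(=O)(OCC(F)(F)F)OCC(F)(F)F | intermediate
26 | potassium salt of 25 (phosphonate carbanion) | [K+].COC(=O)[C-](Br)P(=O)(OCC(F)(F)F)OCC(F)(F)F | intermediate
27 | methyl (2E)-2-bromo-5-(furan-3-yl)pent-2-enoate | COC(=O)/C(Br)=C\CCc1ccoc1 | intermediate
28 | alkylzinc iodide from 18 (C–I replaced by C–ZnI) | C=C(C)[C@@H](C/C=C(\C)CC/C=C(/CCC=C(C)C)C(=O)OC)CC[Zn]I | intermediate
29 | dimethyl (2Z,6E,9R,12Z)-12-[3-(furan-3-yl)propylidene]-6-methyl-2-(4-methylpent-3-en-1-yl)-9-(prop-1-en-2-yl)tridec-2,6-dienedioate | C=C(C)[C@@H](C/C=C(\C)CC/C=C(/CCC=C(C)C)C(=O)OC)CC/C(=C/CCc1ccoc1)C(=O)OC | intermediate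
30 | (2Z,6E,9R,12Z)-12-[3-(furan-3-yl)propylidene]-6-methyl-2-(4-methylpent-3-en-1-yl)-9-(prop-1-en-2-yl)tridec-2,6-dienedioic acid | C=C(C)[C@@H](C/C=C(\C)CC/C=C(/CCC=C(C)C)C(=O)O)CC/C(=C/CCc1ccoc1)C(=O)O | target

Total step count: 16.
Longest linear sequence: 10 steps (steps 1, 2, 3, 4, 5, 6, 8, 9, 15, 16, from (R)-carvone).

Steps most likely to fail

Step 15. The zinc insertion passes through a surface-bound radical that may cyclise 5-exo onto the C6=C7 alkene or be quenched to the alkane. In the coupling itself, the α-palladated enoate may lose its geometry or the alkyl group may undergo β-hydride elimination. The fallback sets out from 18 and comes back at 29. The sodium anion 14 of phosphonate 12 is alkylated with iodide 18 (DMF, 25 to 40 °C) to give the α-alkylated phosphonate dimethyl (2Z,6E,9R)-12-[bis(2,2,2-trifluoroethoxy)phosphoryl]-6-methyl-2-(4-methylpent-3-en-1-yl)-9-(prop-1-en-2-yl)tridec-2,6-dienedioate F1 as a mixture of epimers at the phosphorus-bearing carbon. A Still–Gennari olefination of its potassium anion (KN(SiMe3)2, 18-crown-6, THF, −78 °C) with aldehyde 23 should then give 29. The bond is thus made by SN2 alkylation and the Z-geometry by the olefination.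

Step 4. The two regioisomeric alkenylzirconium species may not equilibrate fully, and the excess hydride needed for equilibration may also hydrozirconate the isopropenyl group. The fallback sets out from 5 and comes back at 7. Palladium-catalysed syn-hydrostannation (PdCl2(PPh3)2 cat., Bu3SnH, THF, 0 °C), which does not touch isolated alkenes, should give (3S,5E)-3-(prop-1-en-2-yl)-6-(tributylstannyl)hept-5-en-1-ol F2 after chromatographic removal of its regioisomer. Iododestannylation with retention (I2, CH2Cl2, 0 °C) returns 7.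

Step 14. The E-selectivity of the bromo-olefination may erode, or the reagent anion may lose bromine before it meets the aldehyde. The fallback sets out from 23 and comes back at 29.
- Corey–Fuchs olefination (CBr4, PPh3, CH2Cl2, 0 °C) gives 3-(4,4-dibromobut-3-en-1-yl)furan F3.
- n-BuLi (2 equiv, THF, −78 °C) followed by ClCO2Me gives methyl 5-(furan-3-yl)pent-2-ynoate F4.
- Syn-hydrostannation (Pd(PPh3)4 cat., Bu3SnH, THF) puts tin on the α-carbon, cis to the new vinylic hydrogen, and gives methyl (2E)-5-(furan-3-yl)-2-(tributylstannyl)pent-2-enoate F5.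
- I2 (CH2Cl2, 0 °C) gives methyl (2E)-5-(furan-3-yl)-2-iodopent-2-enoate F6, whose geometry is fixed by the syn addition.
- F6 replaces 27 in the coupling of step 15 and should give 29.

Further compounds
F1 | step 15 | dimethyl (2Z,6E,9R)-12-[bis(2,2,2-trifluoroethoxy)phosphoryl]-6-methyl-2-(4-methylpent-3-en-1-yl)-9-(prop-1-en-2-yl)tridec-2,6-dienedioate (C12 epimers) | C=C(C)[C@@H](C/C=C(\C)CC/C=C(/CCC=C(C)C)C(=O)OC)CCC(C(=O)OC)P(=O)(OCC(F)(F)F)OCC(F)(F)F
F2 | step 4 | (3S,5E)-3-(prop-1-en-2-yl)-6-(tributylstannyl)hept-5-en-1-ol | C=C(C)[C@@H](C/C=C(\C)[Sn](CCCC)(CCCC)CCCC)CCO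
F3 | step 14 | 3-(4,4-dibromobut-3-en-1-yl)furan | BrC(Br)=CCCc1ccoc1
F4 | step 14 | methyl 5-(furan-3-yl)pent-2-ynoate | COC(=O)C#CCCc1ccoc1
F5 | step 14 | methyl (2E)-5-(furan-3-yl)-2-(tributylstannyl)pent-2-enoate | COC(=O)/C(=C\CCc1ccoc1)[Sn](CCCC)(CCCC)CCCC
F6 | step 14 | methyl (2E)-5-(furan-3-yl)-2-iodopent-2-enoate | COC(=O)/C(I)=C\CCc1ccoc1
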